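Wednesday's run, charged with half the substrate of Thursday's and with the same reagent and free catalyst, has also made half the product at the last reading, so at those charges of reagent and free catalyst the rate past the opening minutes goes close to c(substrate) to the first power, and one constant can be carried between the flasks that share them.

| setting | Thursday's | Friday's | Wednesday's | Monday's | Sunday's |
|---|---|---|---|---|---|
| substrate | 1.00 M | 0.600 M | 0.500 M | 1.00 M | 1.00 M |
| reagent | 2.50 M | 2.10 M | 2.50 M | 2.50 M | 2.50 M |
| free catalyst | 0.0500 M | 0.0500 M | 0.0500 M | 0.0750 M | 0.0500 M |
| time |  |  |  |  | 18 min |

| Thursday's run: time / min | Thursday's run: [product] / M | Friday's run: time / min | Friday's run: [product] / M | Wednesday's run: time / min | Wednesday's run: [product] / M | Monday's run: time / min | Monday's run: [product] / M |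
|---|---|---|---|---|---|---|---|
| 1.2 | 0.087 | 1.2 | 0.041 | 1.2 | 0.038 | 1.2 | 0.140 |
| 2.4 | 0.193 | 2.4 | 0.116 | 2.4 | 0.099 | 2.4 | 0.303 |
| 3.6 | 0.304 | 3.6 | 0.173 | 3.6 | 0.153 | 3.6 | 0.441 |
| 4.9 | 0.396 | 4.9 | 0.223 | 4.9 | 0.199 | 4.9 | 0.558 |
| 6.1 | 0.464 | 6.1 | 0.268 | 6.1 | 0.243 | 6.1 | 0.637 |
| 7.3 | 0.532 | 7.3 | 0.310 | 7.3 | 0.271 | 7.3 | 0.705 |

(readings scatter by 0.003 M)

- the exponent of [substrate] in the starting rate at the charge of the Thursday's run (at the point where two percent of the substrate have become product) (one fixed amount of product, the same in the runs compared)
- the exponent of [reagent] in the starting rate at the charge of the Thursday's run (at the point where two percent of the substrate have become product)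
- the Friday's run starts with 0.400 M less of substrate and of reagent than the Thursday's run, and with no product. Compared where both hold the same amount of substrate, once fifteen percent of what the Friday's run was charged with has turned into product, is the Friday's run faster, slower or alike (within a tenth)?
- product in the Sunday's run at 18 min, as a share of the substrate charged

- Overall: substrate + reagent -> product, with free catalyst as catalyst.
- Constant volume, constant temperature.
- What is held in complexes is read along with the free species.
- An order is taken over about fifteen percent of the charge, up and down.

I draw Thursday's curve landmark by landmark, and the first thing to watch in a repeat is its opening.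

1. Over the first 1.2 min Thursday's run averages 0.0725 M min⁻¹, and over the next interval it averages 0.0883 M min⁻¹, which is faster, so the curve opens with a lag and does not begin at its steepest.

2. Between 4.9 min and 7.3 min Thursday's c(substrate) falls from 0.604 M to 0.468 M, which gives 0.106 min⁻¹ for the late constant, the rate per unit of c(substrate) once the opening is past, a pseudo-first-order constant as I read it.

3. Thursday's product crosses half of the charge at 6.74 min by interpolation, later than the 6.54 min that the late constant gives counted from zero, so the lag costs a fraction of a minute.

4. Substrate is the limiting reagent, with less charged than reagent, so the level is 1.00 M of product. Sunday's run has Thursday's charge, and carrying the last reading forward with the late constant gives me 85.0% at 18 min.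

5. Friday's run gives its own late constant of 0.109 min⁻¹, which is 1.03 times Thursday's, so at equal substrate I call the two alike.

6. The two orders at the two-percent point lie inside the opening, where the late constant doesn't reach, so I put no figure of my own on them.

The forecast gives 0.9 for substrate, 0.4 for reagent, alike and 84%, a share just under mine, and it says of the early point that “the run is still partly in the lag, so the apparent orders drop a little”.

The simulation gives 0.70 for substrate and 0.19 for reagent, both below the forecast's, then alike and 84.8%.

    active catalyst + reagent ⇌ catalyst-reagent complex, settled at all times (1.110 M⁻¹)
    catalyst-reagent complex + substrate → product + active catalyst (4.008 M⁻¹ min⁻¹)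
    free catalyst → active catalyst (2.592 min⁻¹)
    active catalyst + impurity → spent catalyst

At the two-percent point Thursday's run goes at 0.077 M min⁻¹ against the 0.104 M min⁻¹ that the late constant gives at that c(substrate), a share of 74.0%. Wednesday's run, making the same product more slowly, goes at 0.046 M min⁻¹ against its 0.0510 M min⁻¹, a share of 90.2%. Their rates therefore stand at 0.60 to one, and the order in substrate comes out low because the step from free catalyst to active catalyst is slow: with that step instant the order is 1.0.

(The data were computed from invented constants.)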